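Ring A is built by a Diels–Alder benzannulation. Its C5–C6–C7–C8 edge (O, H, O, OMe) is the four-carbon chain of methyl 4-methoxyacetoacetate, used as a 1,3-bis(silyloxy)-1,4-dimethoxydiene. C4a and C8a are the alkyne carbons of a bromoynone that already carries C2, C3, C4, both prenyl ethers and ring B. One operation forms C5–C4a and C8–C8a, aromatises by loss of methanol, and leaves bromine on C8a as the only site for O1. The ynone comes from a glycolic N-methoxy-N-methylamide and 4-(prenyloxy)benzoic acid. Enol-ether hydrolysis and copper-catalysed O-arylation then close ring C.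

Key step: step 9

Remarks on the chemistry:
- Abbreviations: prenyl = 3-methylbut-2-en-1-yl; TBS = tert-butyldimethylsilyl; MOM = methoxymethyl.
- Protecting-group design: the C5 and C7 oxygens are TBS ethers, brought in by the diene, and stay silylated until the enol ether is gone. A free C5–OH beside a β-alkoxy enone would add to C2, expel the alkoxide and close ring C through O5, giving the 5-bromo-6-methoxy isomer. The enol ether is MOM rather than methyl because it is installed on oxygen selectively and is removed by acid mild enough for prenyl and aryl TBS ethers.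
- Assumption: the alkene geometries given for the enol ethers and the diene are the expected major isomers; all are erased later (hydrolysis or aromatisation), so isomer mixtures can be carried forward.

Step 1
Reactants: 1 2-chloro-N-methoxy-N-methylacetamide; 2 3-methylbut-2-en-1-ol (prenol)
Product: 3 N-methoxy-N-methyl-2-(prenyloxy)acetamide
Conditions: NaH, THF, 0 °C; then 1, n-Bu4NI (cat.), 0 °C → rt
Reagents that add atoms: none
Why: Williamson ether synthesis, in which sodium prenoxide should displace the activated α-chloride by SN2 faster than it attacks the poorly electrophilic N-methoxy-N-methylamide carbonyl.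

Step 2
Reactants: 4 4-hydroxybenzoic acid; 5 prenyl bromide
Product: 7 4-(prenyloxy)benzoic acid, via prenyl 4-(prenyloxy)benzoate 6 (not isolated)
Conditions: K2CO3, DMF, rt; then 2 M aq. NaOH, MeOH, 60 °C; 1 M HCl, 0 °C
Reagents that add atoms: sodium hydroxide, [Na+].[OH-]
Why: Carbonate-mediated SN2 alkylation of phenoxide and carboxylate by the allylic bromide gives ester ether 6, whose ester alone is saponified by acyl–oxygen cleavage while the aryl prenyl ether is inert to base.

Step 3
Reactants: 3 N-methoxy-N-methyl-2-(prenyloxy)acetamide; 7 4-(prenyloxy)benzoic acid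
Product: 9 N-methoxy-N-methyl-3-oxo-2-(prenyloxy)-3-[4-(prenyloxy)phenyl]propanamide (racemic), via 4-(prenyloxy)benzoyl chloride 8 (not isolated)
Conditions: 7, Me2C=C(Cl)NMe2, CH2Cl2, rt; then added to 3 (2.1 equiv), LiHMDS (2.1 equiv), THF, −78 °C; AcOH quench
Reagents that add atoms: none
Why: Claisen-type C-acylation of the lithium amide enolate by the acid chloride, in which the second equivalent of enolate takes the acidic proton of the β-keto amide, the acid chloride is made without HCl so the prenyl ether is not exposed to acid, and −78 °C keeps the α-allyloxy enolate from [2,3]-Wittig rearrangement.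

Step 4
Reactants: 9 N-methoxy-N-methyl-3-oxo-2-(prenyloxy)-3-[4-(prenyloxy)phenyl]propanamide
Product: 10 (E)-N-methoxy-3-(methoxymethoxy)-N-methyl-2-(prenyloxy)-3-[4-(prenyloxy)phenyl]prop-2-enamide (MOM-oxy group cis to the amide carbonyl)
Conditions: NaH, THF, 0 °C; MOMCl, 0 °C → rt
Reagents that add atoms: chloromethyl methyl ether, COCCl
Why: O-alkylation of the chelated sodium enolate of the β-keto amide by the hard, oxocarbenium-like chloromethyl ether should give the enol ether, since C-alkylation at the fully substituted α-carbon cannot compete and the chelate places the new MOM-oxy group cis to the amide carbonyl.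

Step 5
Reactants: 10 (E)-N-methoxy-3-(methoxymethoxy)-N-methyl-2-(prenyloxy)-3-[4-(prenyloxy)phenyl]prop-2-enamide; 11 ethynyltrimethylsilane
Product: 12 (E)-1-(methoxymethoxy)-2-(prenyloxy)-1-[4-(prenyloxy)phenyl]-5-(trimethylsilyl)pent-1-en-4-yn-3-one
Conditions: 11, n-BuLi, THF, −78 °C; then 10, −78 → −20 °C; cold aq. NH4Cl
Reagents that add atoms: none
Why: Ketone synthesis from an N-methoxy-N-methylamide, in which the slim lithium acetylide adds once to the hindered acrylamide to give a chelated tetrahedral intermediate that collapses to the ynone only on quench, and the substrate has no acidic hydrogen left.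

Step 6
Reactants: 12 (E)-1-(methoxymethoxy)-2-(prenyloxy)-1-[4-(prenyloxy)phenyl]-5-(trimethylsilyl)pent-1-en-4-yn-3-one
Product: 13 (E)-5-bromo-1-(methoxymethoxy)-2-(prenyloxy)-1-[4-(prenyloxy)phenyl]pent-1-en-4-yn-3-one
Conditions: NBS, AgNO3 (10 mol%), acetone, rt, dark
Reagents that add atoms: N-bromosuccinimide, O=C1CCC(=O)N1Br
Why: Silver-catalysed bromodesilylation, in which AgNO3 turns the alkynylsilane into a silver acetylide that NBS should brominate much faster than it attacks the isolated prenyl alkenes or the push–pull enol ether in dry acetone.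

Step 7
Reactants: 14 methyl 4-methoxy-3-oxobutanoate (methyl 4-methoxyacetoacetate)
Product: 15 methyl (Z)-3-(TBS-oxy)-4-methoxybut-2-enoate
Conditions: TBSOTf, Et3N, CH2Cl2, 0 °C
Reagents that add atoms: tert-butyldimethylsilyl trifluoromethanesulfonate, CC(C)(C)[Si](C)(C)OS(=O)(=O)C(F)(F)F
Why: O-silylation of the β-keto ester enol with a silyl triflate and amine base gives the ester-conjugated (Z)-silyloxy enoate, the only enol of this substrate that is formed under these conditions.

Step 8
Reactants: 15 methyl (Z)-3-(TBS-oxy)-4-methoxybut-2-enoate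
Product: 16 (1Z,3Z)-1,3-bis(TBS-oxy)-1,4-dimethoxybuta-1,3-diene
Conditions: LDA, THF, −78 °C; TBSCl, DMPU, −78 → 0 °C
Reagents that add atoms: tert-butyldimethylsilyl chloride, CC(C)(C)[Si](C)(C)Cl
Why: γ-Deprotonation of the silyloxy enoate by LDA gives the extended ester dienolate, which TBSCl in the presence of DMPU silylates on oxygen to give the silyl ketene acetal diene.

Step 9
Reactants: 13 (E)-5-bromo-1-(methoxymethoxy)-2-(prenyloxy)-1-[4-(prenyloxy)phenyl]pent-1-en-4-yn-3-one; 16 (1Z,3Z)-1,3-bis(TBS-oxy)-1,4-dimethoxybuta-1,3-diene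
Product: 18 (E)-1-[2-bromo-4,6-bis(TBS-oxy)-3-methoxyphenyl]-3-(methoxymethoxy)-2-(prenyloxy)-3-[4-(prenyloxy)phenyl]prop-2-en-1-one, via cis-dimethoxycyclohexa-1,4-diene cycloadduct 17 (not isolated)
Conditions: 16 (1.5 equiv), PhMe, 25 → 60 °C; then SiO2, CH2Cl2, rt
Reagents that add atoms: none
Why: A normal-electron-demand Diels–Alder reaction, concerted but strongly asynchronous (in the limit a Mukaiyama–Michael addition followed by ring closure), joins diene C4 (the CH–OMe carbon, future C8) to the bromine-bearing β-carbon of the ynone (future C8a) and the ketene-acetal carbon C1 (future C5) to the α-carbon (future C4a), giving cyclohexadiene 17. The closest known reaction type is the cycloaddition–aromatisation of 1-alkoxy-1,3-bis(silyloxy)buta-1,3-dienes with alkynyl ketones, alkynoates and haloalkynes to give resorcinol derivatives. Ring A is closed by the intermolecular (4+2) cycloaddition itself, or in the stepwise limit by 6-exo-trig attack of the allenolate α-carbon on the silyloxycarbenium carbon. No stereocentre survives, because the two sp3 centres of 17 disappear when the ketal methoxy group ionises (silica as proton source) to a silyloxy-stabilised arenium ion that sheds the C8 proton; methanol rather than silanol should therefore leave, and both TBS groups stay on the C5 and C7 oxygens. The selectivity needed is regiochemical and is secured by matched polarity: the 1,1-dioxy and 3-silyloxy donors make C4 the nucleophilic diene terminus, and the ketone makes the bromine-bearing carbon the electrophilic alkyne terminus. Bromine sits on an sp2 carbon of 17, cannot be eliminated, and is carried to C8a.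

Step 10
Reactants: 18 (E)-1-[2-bromo-4,6-bis(TBS-oxy)-3-methoxyphenyl]-3-(methoxymethoxy)-2-(prenyloxy)-3-[4-(prenyloxy)phenyl]prop-2-en-1-one
Product: 19 1-[2-bromo-4,6-bis(TBS-oxy)-3-methoxyphenyl]-2-(prenyloxy)-3-[4-(prenyloxy)phenyl]propane-1,3-dione (racemic and enolisable)
Conditions: 0.5 M aq. HCl, THF, 0 °C → rt
Reagents that add atoms: none
Why: Hydrolysis of a vinylogous MOM ester, in which protonation of the enone lets the methoxymethyl cation leave from oxygen, should free the 1,3-diketone under acid too mild for the aryl TBS and prenyl ethers, and with O5 silylated no phenol can add to C2.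

Step 11
Reactants: 19 1-[2-bromo-4,6-bis(TBS-oxy)-3-methoxyphenyl]-2-(prenyloxy)-3-[4-(prenyloxy)phenyl]propane-1,3-dione
Product: 21 5,7-dihydroxy-8-methoxy-3-(prenyloxy)-2-[4-(prenyloxy)phenyl]-4H-chromen-4-one, via 5,7-bis(TBS-oxy) flavone 20 (not isolated)
Conditions: CuI (10 mol%), 1,10-phenanthroline (20 mol%), K3PO4, 1,4-dioxane, 80 °C; then TBAF, AcOH, THF, 0 °C
Reagents that add atoms: none
Why: Ullmann-type intramolecular O-arylation, in which the potassium enolate of the 1,3-diketone binds monovalent copper and its distal oxygen displaces bromide at C8a in the only feasible (six-membered) ring closure, after which buffered fluoride removes both aryl silyl ethers without touching the prenyl ethers.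

Compound list
1 | 2-chloro-N-methoxy-N-methylacetamide | CON(C)C(=O)CCl | starting material
2 | 3-methylbut-2-en-1-ol (prenol) | CC(C)=CCO | starting material
3 | N-methoxy-N-methyl-2-(prenyloxy)acetamide | CON(C)C(=O)COCC=C(C)C | intermediate
4 | 4-hydroxybenzoic acid | O=C(O)c1ccc(O)cc1 | starting material
5 | prenyl bromide (1-bromo-3-methylbut-2-ene) | CC(C)=CCBr | starting material
6 | prenyl 4-(prenyloxy)benzoate | CC(C)=CCOC(=O)c1ccc(OCC=C(C)C)cc1 | intermediate (not isolated)
7 | 4-(prenyloxy)benzoic acid | CC(C)=CCOc1ccc(cc1)C(=O)O | intermediate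
8 | 4-(prenyloxy)benzoyl chloride | CC(C)=CCOc1ccc(cc1)C(=O)Cl | intermediate (not isolated)
9 | N-methoxy-N-methyl-3-oxo-2-(prenyloxy)-3-[4-(prenyloxy)phenyl]propanamide (racemic) | CON(C)C(=O)C(OCC=C(C)C)C(=O)c1ccc(OCC=C(C)C)cc1 | intermediate
10 | (E)-N-methoxy-3-(methoxymethoxy)-N-methyl-2-(prenyloxy)-3-[4-(prenyloxy)phenyl]prop-2-enamide | COCO/C(=C(/OCC=C(C)C)C(=O)N(C)OC)c1ccc(OCC=C(C)C)cc1 | intermediate
11 | ethynyltrimethylsilane | C#C[Si](C)(C)C | starting material
12 | (E)-1-(methoxymethoxy)-2-(prenyloxy)-1-[4-(prenyloxy)phenyl]-5-(trimethylsilyl)pent-1-en-4-yn-3-one | COCO/C(=C(/OCC=C(C)C)C(=O)C#C[Si](C)(C)C)c1ccc(OCC=C(C)C)cc1 | intermediate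
13 | (E)-5-bromo-1-(methoxymethoxy)-2-(prenyloxy)-1-[4-(prenyloxy)phenyl]pent-1-en-4-yn-3-one | COCO/C(=C(/OCC=C(C)C)C(=O)C#CBr)c1ccc(OCC=C(C)C)cc1 | intermediate
14 | methyl 4-methoxy-3-oxobutanoate | COCC(=O)CC(=O)OC | starting material
15 | methyl (Z)-3-(TBS-oxy)-4-methoxybut-2-enoate | COC/C(=C/C(=O)OC)O[Si](C)(C)C(C)(C)C | intermediate
16 | (1Z,3Z)-1,3-bis(TBS-oxy)-1,4-dimethoxybuta-1,3-diene | CO/C=C(O[Si](C)(C)C(C)(C)C)/C=C(/OC)O[Si](C)(C)C(C)(C)C | intermediate
17 | (E)-1-[2-bromo-4,6-bis(TBS-oxy)-cis-3,6-dimethoxycyclohexa-1,4-dien-1-yl]-3-(methoxymethoxy)-2-(prenyloxy)-3-[4-(prenyloxy)phenyl]prop-2-en-1-one (racemic, one enantiomer drawn) | CO[C@@]1(O[Si](C)(C)C(C)(C)C)C=C(O[Si](C)(C)C(C)(C)C)[C@@H](OC)C(Br)=C1C(=O)/C(OCC=C(C)C)=C(\OCOC)c1ccc(OCC=C(C)C)cc1 | intermediate (not isolated)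
18 | (E)-1-[2-bromo-4,6-bis(TBS-oxy)-3-methoxyphenyl]-3-(methoxymethoxy)-2-(prenyloxy)-3-[4-(prenyloxy)phenyl]prop-2-en-1-one | COCO/C(=C(/OCC=C(C)C)C(=O)c1c(O[Si](C)(C)C(C)(C)C)cc(O[Si](C)(C)C(C)(C)C)c(OC)c1Br)c1ccc(OCC=C(C)C)cc1 | intermediate
19 | 1-[2-bromo-4,6-bis(TBS-oxy)-3-methoxyphenyl]-2-(prenyloxy)-3-[4-(prenyloxy)phenyl]propane-1,3-dione (racemic) | COc1c(O[Si](C)(C)C(C)(C)C)cc(O[Si](C)(C)C(C)(C)C)c(C(=O)C(OCC=C(C)C)C(=O)c2ccc(OCC=C(C)C)cc2)c1Br | intermediate
20 | 5,7-bis(TBS-oxy)-8-methoxy-3-(prenyloxy)-2-[4-(prenyloxy)phenyl]-4H-chromen-4-one | COc1c(O[Si](C)(C)C(C)(C)C)cc(O[Si](C)(C)C(C)(C)C)c2c(=O)c(OCC=C(C)C)c(-c3ccc(OCC=C(C)C)cc3)oc12 | intermediate (not isolated)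
21 | 5,7-dihydroxy-8-methoxy-3-(prenyloxy)-2-[4-(prenyloxy)phenyl]-4H-chromen-4-one | COc1c(O)cc(O)c2c(=O)c(OCC=C(C)C)c(-c3ccc(OCC=C(C)C)cc3)oc12 | target

Total step count: 11. Longest linear sequence: 8 steps (steps 2, 3, 4, 5, 6, 9, 10, 11 from 4-hydroxybenzoic acid; equally steps 1, 3, 4, 5, 6, 9, 10, 11).

Steps most likely to fail

Step 9. The polarised addition may stop at an open-chain conjugate adduct after silyl transfer. The diene may abstract bromine from the alkyne, or the first adduct may lose bromide and give an alkynylated product. The hindered, donor-substituted ynone may also react so slowly that prolonged heating sets off sigmatropic rearrangement of the allyl vinyl ether. The fallback moves the annulation to a small, more electrophilic bromoynone and attaches ring B afterwards; it sets out from amide 3 and diene 16 and comes back at diketone 19, so that step 10 is not needed. Lithium (trimethylsilyl)acetylide (from 11 and n-BuLi, THF, −78 °C) is added to 3 to give 1-(prenyloxy)-4-(trimethylsilyl)but-3-yn-2-one F1. NBS with catalytic AgNO3 in acetone converts it into 4-bromo-1-(prenyloxy)but-3-yn-2-one F2, an unhindered bromoynone of the class for which this cycloaddition is established. F2 and 16 in toluene should give 1-[2-bromo-4,6-bis(TBS-oxy)-cis-3,6-dimethoxycyclohexa-1,4-dien-1-yl]-2-(prenyloxy)ethan-1-one F3, which loses methanol on silica to give 1-[2-bromo-4,6-bis(TBS-oxy)-3-methoxyphenyl]-2-(prenyloxy)ethan-1-one F4. Soft-enolisation C-acylation of F4 with acid chloride 8 (MgBr2·OEt2, iPr2NEt, CH2Cl2, 0 °C) then delivers 19.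

Step 11. Oxidative addition at the di-ortho-substituted, electron-rich C8a–Br bond may be slow. On long heating, protodebromination, retro-Claisen cleavage of the diketone or a [2,3]-shift of the prenyl group in the α-prenyloxy enolate could then take over. The fallback converts C8a–Br into C8a–OH and lets that phenol, the only free one, close ring C on the intact enol ether; it sets out from 18 (taken before step 10) and comes back at 20. Miyaura borylation (B2pin2, Pd(dppf)Cl2, KOAc, 1,4-dioxane, 80 °C) gives (E)-1-[4,6-bis(TBS-oxy)-3-methoxy-2-(4,4,5,5-tetramethyl-1,3,2-dioxaborolan-2-yl)phenyl]-3-(methoxymethoxy)-2-(prenyloxy)-3-[4-(prenyloxy)phenyl]prop-2-en-1-one F5. Oxidation with Me3NO in CH2Cl2 at rt gives (E)-1-[4,6-bis(TBS-oxy)-2-hydroxy-3-methoxyphenyl]-3-(methoxymethoxy)-2-(prenyloxy)-3-[4-(prenyloxy)phenyl]prop-2-en-1-one F6. Catalytic PPTS in CH2Cl2 should then induce conjugate addition of the C8a hydroxyl to C2 and loss of methoxymethanol to give 20, which is desilylated with TBAF and AcOH as in step 11.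

Step 6. NBS may brominate the prenyl alkenes, or silver may act as a π-acid and promote addition of the enol-ether oxygen to the alkyne, giving a 4-pyranone with loss of the MOM group. The fallback exchanges silicon for tin, so that neither silver nor excess electrophilic bromine is needed; it sets out from amide 10 and comes back at bromoynone 13. Lithium (tributylstannyl)acetylide (from ethynyltributylstannane and LDA, THF, −78 °C) is added to 10 to give (E)-1-(methoxymethoxy)-2-(prenyloxy)-1-[4-(prenyloxy)phenyl]-5-(tributylstannyl)pent-1-en-4-yn-3-one F7. Uncatalysed bromodestannylation with one equivalent of NBS in THF at −78 → 0 °C should then give 13.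

Further compounds
F1 | step 9 | 1-(prenyloxy)-4-(trimethylsilyl)but-3-yn-2-one | CC(C)=CCOCC(=O)C#C[Si](C)(C)C
F2 | step 9 | 4-bromo-1-(prenyloxy)but-3-yn-2-one | CC(C)=CCOCC(=O)C#CBr
F3 | step 9 | 1-[2-bromo-4,6-bis(TBS-oxy)-cis-3,6-dimethoxycyclohexa-1,4-dien-1-yl]-2-(prenyloxy)ethan-1-one (racemic, one enantiomer drawn) | CO[C@@]1(O[Si](C)(C)C(C)(C)C)C=C(O[Si](C)(C)C(C)(C)C)[C@@H](OC)C(Br)=C1C(=O)COCC=C(C)C
F4 | step 9 | 1-[2-bromo-4,6-bis(TBS-oxy)-3-methoxyphenyl]-2-(prenyloxy)ethan-1-one | COc1c(O[Si](C)(C)C(C)(C)C)cc(O[Si](C)(C)C(C)(C)C)c(C(=O)COCC=C(C)C)c1Br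
F5 | step 11 | (E)-1-[4,6-bis(TBS-oxy)-3-methoxy-2-(4,4,5,5-tetramethyl-1,3,2-dioxaborolan-2-yl)phenyl]-3-(methoxymethoxy)-2-(prenyloxy)-3-[4-(prenyloxy)phenyl]prop-2-en-1-one | COCO/C(=C(/OCC=C(C)C)C(=O)c1c(O[Si](C)(C)C(C)(C)C)cc(O[Si](C)(C)C(C)(C)C)c(OC)c1B2OC(C)(C)C(C)(C)O2)c1ccc(OCC=C(C)C)cc1
F6 | step 11 | (E)-1-[4,6-bis(TBS-oxy)-2-hydroxy-3-methoxyphenyl]-3-(methoxymethoxy)-2-(prenyloxy)-3-[4-(prenyloxy)phenyl]prop-2-en-1-one | COCO/C(=C(/OCC=C(C)C)C(=O)c1c(O[Si](C)(C)C(C)(C)C)cc(O[Si](C)(C)C(C)(C)C)c(OC)c1O)c1ccc(OCC=C(C)C)cc1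
F7 | step 6 | (E)-1-(methoxymethoxy)-2-(prenyloxy)-1-[4-(prenyloxy)phenyl]-5-(tributylstannyl)pent-1-en-4-yn-3-one | COCO/C(=C(/OCC=C(C)C)C(=O)C#C[Sn](CCCC)(CCCC)CCCC)c1ccc(OCC=C(C)C)cc1
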